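**Retrosynthetic overview**
1. Target ⇐ cation exchange and hydrogenolysis ⇐ 3,3'-di-O-benzyl bis-sulfate ⇐ site-selective bis-O-sulfation of 3,3'-di-O-benzylquercetin (7-OH and 4'-OH free; the chelated 5-OH is left bare).
2. Key step: ring C is made last in one thermal operation (C4–C4a acylation plus O1–C2 cyclodehydration) from unprotected phloroglucinol and an α-benzyloxy aroylacetate through an acylketene (Mentzer-type annulation). This replaces both the semisynthesis from quercetin and the usual chalcone/Algar–Flynn–Oyamada or Baker–Venkataraman assembly on a protected phloroacetophenone.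
3. The α-benzyloxy β-keto ester ⇐ aldol addition and oxidation of ethyl benzyloxyacetate with the ring B aldehyde.
4. Ring B aldehyde ⇐ protocatechualdehyde by dianion-controlled 3-O-benzylation, then 4-O-silylation.
5. Ring order: rings B and A are bought, ring C is formed last.

Assumption: the target has no stereocentre, so no enantiocontrol is needed; the neutral bis(hydrogen sulfate) drawn is delivered by cold cation exchange of its bis(triethylammonium) salt, which is the stable storage form.

**Route**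

Step 1
Reactants: 1 3,4-dihydroxybenzaldehyde
Product: 2 3-(benzyloxy)-4-hydroxybenzaldehyde
Conditions: NaH (2.05 equiv), DMSO, rt, 1 h; BnBr (1.0 equiv), rt, 3 h; aq. HCl
Reagents that add atoms: benzyl bromide BrCc1ccccc1
Why: Williamson etherification of the catechol dianion: the 4-oxide is delocalised into the para-formyl group, so the more nucleophilic 3-oxide takes the single equivalent of benzyl bromide (the monoanion would alkylate at O-4 instead); no stereocentre is formed.

Step 2
Reactants: 2 3-(benzyloxy)-4-hydroxybenzaldehyde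
Product: 3 3-(benzyloxy)-4-[(tert-butyldimethylsilyl)oxy]benzaldehyde
Conditions: TBSCl (1.2 equiv), imidazole (2 equiv), DMF, rt, 2 h
Reagents that add atoms: tert-butyldimethylsilyl chloride CC(C)(C)[Si](C)(C)Cl
Why: Imidazole-promoted silyl ether formation masks the only acidic proton before the enolate chemistry and marks the oxygen that will later carry the 4'-sulfate; no stereocentre is formed.

Step 3
Reactants: 3 3-(benzyloxy)-4-[(tert-butyldimethylsilyl)oxy]benzaldehyde; 4 ethyl 2-(benzyloxy)acetate (1.2 equiv)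
Product: 5 ethyl 2-(benzyloxy)-3-{3-(benzyloxy)-4-[(tert-butyldimethylsilyl)oxy]phenyl}-3-hydroxypropanoate (racemic syn/anti mixture)
Conditions: LiN(iPr)2 (1.2 equiv), 4, THF, −78 °C, 30 min; then 3, −78 °C, 45 min; AcOH quench at −78 °C
Reagents that add atoms: none
Why: Directed aldol addition of the preformed lithium glycolate enolate to a non-enolisable aryl aldehyde at low temperature; the two new stereocentres form as a racemic diastereomer mixture, which is irrelevant because one is oxidised in step 4 and the other becomes sp2 in step 5.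

Step 4
Reactants: 5 ethyl 2-(benzyloxy)-3-{3-(benzyloxy)-4-[(tert-butyldimethylsilyl)oxy]phenyl}-3-hydroxypropanoate
Product: 6 ethyl 2-(benzyloxy)-3-{3-(benzyloxy)-4-[(tert-butyldimethylsilyl)oxy]phenyl}-3-oxopropanoate (racemic)
Conditions: Dess–Martin periodinane (1.2 equiv), CH2Cl2, 0 °C → rt, 1 h
Reagents that add atoms: none
Why: Dess–Martin oxidation of the benzylic secondary alcohol to the β-keto ester under neutral conditions that leave the aryl silyl ether, both benzyl ethers and the ester intact; the remaining α-centre is racemic and enolisable.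

Step 5
Reactants: 6 ethyl 2-(benzyloxy)-3-{3-(benzyloxy)-4-[(tert-butyldimethylsilyl)oxy]phenyl}-3-oxopropanoate; 7 benzene-1,3,5-triol (phloroglucinol, anhydrous, 2 equiv)
Product: 10 3-(benzyloxy)-2-[3-(benzyloxy)-4-hydroxyphenyl]-5,7-dihydroxy-4H-chromen-4-one (3,3'-di-O-benzylquercetin), via acylketene 8 (not isolated), via silyl flavone 9 (not isolated)
Conditions: Ph2O, 250 °C, N2 sweep, 1.5 h; cool, aqueous wash; then Bu4NF/AcOH (1.5 equiv each), THF, 0 °C → rt, 1 h
Reagents that add atoms: none
Why: Mentzer-type thermal chromone annulation: the β-keto ester loses ethanol to the acylketene, which C-acylates the highly nucleophilic, symmetrical phloroglucinol, and the neighbouring phenol then cyclodehydrates onto the aryl ketone to close ring C with the 3-oxygen already in place as its benzyl ether; fluoride then removes the silyl group, and the symmetry of phloroglucinol allows only one regioisomer and no stereocentre.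

Step 6
Reactants: 10 3-(benzyloxy)-2-[3-(benzyloxy)-4-hydroxyphenyl]-5,7-dihydroxy-4H-chromen-4-one
Product: 11 bis(triethylammonium) salt of 3,3'-di-O-benzylquercetin 4',7-bis(O-sulfate)
Conditions: Et3N·SO3 (3 equiv), Et3N (3 equiv), DMF, 40 °C, 16 h; C18 chromatography (MeCN/aq. triethylammonium acetate)
Reagents that add atoms: sulfur trioxide–triethylamine complex CC[N+](CC)(CC)S(=O)(=O)[O-]
Why: O-sulfation of phenols with an amine–sulfur trioxide complex: the 7-OH and 4'-OH are the only free, acidic, unchelated phenols, while the 5-OH is held in a hydrogen bond to the 4-carbonyl and does not react with a small excess of reagent at 40 °C.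

Step 7
Reactants: 11 bis(triethylammonium) salt of 3,3'-di-O-benzylquercetin 4',7-bis(O-sulfate)
Product: 13 3',5-dihydroxy-4',7-bis(sulfooxy)flavonol (quercetin 4',7-bis(hydrogen sulfate)), via triethylammonium salt 12 (not isolated)
Conditions: H2 (1 atm), 10% Pd/C, MeOH–THF, rt, 3 h; filter; then sulfonated polystyrene cation-exchange resin (H+ form), H2O, 0 °C; freeze-dry at once
Reagents that add atoms: none
Why: Catalytic hydrogenolysis cleaves the aryl and enol benzyl ethers while aryl sulfate monoester anions and the tetrasubstituted chromone C2=C3 bond are inert to Pd/C and hydrogen at 1 atm; cation exchange then replaces triethylammonium by protons, and the achiral target needs no stereocontrol.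

**Compound list**
1 | 3,4-dihydroxybenzaldehyde | O=Cc1ccc(O)c(O)c1 | starting material
2 | 3-(benzyloxy)-4-hydroxybenzaldehyde | O=Cc1ccc(O)c(OCc2ccccc2)c1 | intermediate
3 | 3-(benzyloxy)-4-[(tert-butyldimethylsilyl)oxy]benzaldehyde | O=Cc1ccc(O[Si](C)(C)C(C)(C)C)c(OCc2ccccc2)c1 | intermediate
4 | ethyl 2-(benzyloxy)acetate | CCOC(=O)COCc1ccccc1 | starting material
5 | ethyl 2-(benzyloxy)-3-{3-(benzyloxy)-4-[(tert-butyldimethylsilyl)oxy]phenyl}-3-hydroxypropanoate (racemic syn/anti mixture) | CCOC(=O)C(OCc1ccccc1)C(O)c1ccc(O[Si](C)(C)C(C)(C)C)c(OCc2ccccc2)c1 | intermediate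
6 | ethyl 2-(benzyloxy)-3-{3-(benzyloxy)-4-[(tert-butyldimethylsilyl)oxy]phenyl}-3-oxopropanoate (racemic) | CCOC(=O)C(OCc1ccccc1)C(=O)c1ccc(O[Si](C)(C)C(C)(C)C)c(OCc2ccccc2)c1 | intermediate
7 | benzene-1,3,5-triol (phloroglucinol) | Oc1cc(O)cc(O)c1 | starting material
8 | 2-(benzyloxy)-3-{3-(benzyloxy)-4-[(tert-butyldimethylsilyl)oxy]phenyl}-3-oxoprop-1-en-1-one (acylketene) | O=C=C(OCc1ccccc1)C(=O)c1ccc(O[Si](C)(C)C(C)(C)C)c(OCc2ccccc2)c1 | intermediate
9 | 3-(benzyloxy)-2-{3-(benzyloxy)-4-[(tert-butyldimethylsilyl)oxy]phenyl}-5,7-dihydroxy-4H-chromen-4-one | O=c1c(OCc2ccccc2)c(-c2ccc(O[Si](C)(C)C(C)(C)C)c(OCc3ccccc3)c2)oc2cc(O)cc(O)c12 | intermediate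
10 | 3-(benzyloxy)-2-[3-(benzyloxy)-4-hydroxyphenyl]-5,7-dihydroxy-4H-chromen-4-one (3,3'-di-O-benzylquercetin) | O=c1c(OCc2ccccc2)c(-c2ccc(O)c(OCc3ccccc3)c2)oc2cc(O)cc(O)c12 | intermediate
11 | bis(triethylammonium) 3-(benzyloxy)-2-[3-(benzyloxy)-4-(sulfonatooxy)phenyl]-5-hydroxy-4-oxo-4H-chromen-7-yl sulfate | O=c1c(OCc2ccccc2)c(-c2ccc(OS(=O)(=O)[O-])c(OCc3ccccc3)c2)oc2cc(OS(=O)(=O)[O-])cc(O)c12.CC[NH+](CC)CC.CC[NH+](CC)CC | intermediate
12 | bis(triethylammonium) 3,5-dihydroxy-2-[3-hydroxy-4-(sulfonatooxy)phenyl]-4-oxo-4H-chromen-7-yl sulfate | O=c1c(O)c(-c2ccc(OS(=O)(=O)[O-])c(O)c2)oc2cc(OS(=O)(=O)[O-])cc(O)c12.CC[NH+](CC)CC.CC[NH+](CC)CC | intermediate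
13 | 3',5-dihydroxy-4',7-bis(sulfooxy)flavonol (achiral) | O=c1c(O)c(-c2ccc(OS(=O)(=O)O)c(O)c2)oc2cc(OS(=O)(=O)O)cc(O)c12 | target

**Summary**
Total step count: 7. Longest linear sequence: 7 steps (1 → 13); compounds 4 and 7 are bought and enter directly.

Steps most likely to fail:

Step 5 (thermal annulation). The risks are Pechmann-type coumarin formation, loss of benzyl groups at 250 °C and a low yield from the α-alkoxy ketoester. The fallback sets out from 3 and 7 and comes back at 10, closing ring C by aroylation, Baker–Venkataraman shift and cyclodehydration instead of through an acylketene. Phloroglucinol 7 is C-acylated with benzyloxyacetonitrile under Houben–Hoesch conditions (ZnCl2, HCl gas, Et2O, 0 °C; then H2O, reflux) to 2-(benzyloxy)-1-(2,4,6-trihydroxyphenyl)ethan-1-one F1. Aldehyde 3 is oxidised (NaClO2, NaH2PO4, 2-methyl-2-butene, tBuOH–H2O) to 3-(benzyloxy)-4-[(tert-butyldimethylsilyl)oxy]benzoic acid F2, which oxalyl chloride and catalytic DMF turn into 3-(benzyloxy)-4-[(tert-butyldimethylsilyl)oxy]benzoyl chloride F3. F1 and F3 (3.3 equiv) with DBU in pyridine at 80 °C give, by per-O-aroylation, acyl shift to the α-carbon and cyclodehydration, the 5,7-bis-O-aroylated 3-benzyloxyflavone F4. Without purification, LiOH in THF–H2O cleaves its two aryl esters and three aryl silyl ethers to give 10.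

Step 1 (3-O-selective benzylation). The risks are 4-O- and bis-benzylated by-products if the dianion is not fully formed. The fallback sets out from 1 and comes back at 2, using the opposite, monoanion selectivity as a relay. Allyl bromide, NaHCO3 and NaI in DMF at 40 °C alkylate the more acidic 4-OH to give 4-(allyloxy)-3-hydroxybenzaldehyde F5. BnBr and K2CO3 in DMF then give 4-(allyloxy)-3-(benzyloxy)benzaldehyde F6. Catalytic Pd(PPh3)4 (zerovalent palladium) with K2CO3 in MeOH at rt transfers the allyl group to methoxide and frees the 4-OH, giving 2.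

Step 6 (bis-sulfation). The risks are incomplete sulfation, some 5-O-sulfation and difficult purification of the salt; the free-acid isolation in step 7 is also delicate. The fallback sets out from 10 and comes back at 13, using a masked sulfate diester instead of direct sulfation. 2,2,2-Trichloroethyl chlorosulfate (2.4 equiv) with Et3N and DMAP in THF at 0 °C → rt gives the neutral, silica-stable 3,3'-di-O-benzylquercetin 4',7-bis(2,2,2-trichloroethyl sulfate) F7, whose regiochemistry can be checked by NMR. Pd/C and HCO2NH4 in MeOH at rt then remove both trichloroethyl groups (reductive β-elimination) and both benzyl ethers in one operation, giving the bis(ammonium) salt of quercetin 4',7-bis(O-sulfate) F8. The same cold H+ cation exchange as in step 7 gives 13.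

**Further compounds**
F1 | step 5 | 2-(benzyloxy)-1-(2,4,6-trihydroxyphenyl)ethan-1-one | O=C(COCc1ccccc1)c1c(O)cc(O)cc1O
F2 | step 5 | 3-(benzyloxy)-4-[(tert-butyldimethylsilyl)oxy]benzoic acid | O=C(O)c1ccc(O[Si](C)(C)C(C)(C)C)c(OCc2ccccc2)c1
F3 | step 5 | 3-(benzyloxy)-4-[(tert-butyldimethylsilyl)oxy]benzoyl chloride | O=C(Cl)c1ccc(O[Si](C)(C)C(C)(C)C)c(OCc2ccccc2)c1
F4 | step 5 | 3-(benzyloxy)-2-{3-(benzyloxy)-4-[(tert-butyldimethylsilyl)oxy]phenyl}-4-oxo-4H-chromene-5,7-diyl bis{3-(benzyloxy)-4-[(tert-butyldimethylsilyl)oxy]benzoate} | O=c1c(OCc2ccccc2)c(-c2ccc(O[Si](C)(C)C(C)(C)C)c(OCc3ccccc3)c2)oc2cc(OC(=O)c3ccc(O[Si](C)(C)C(C)(C)C)c(OCc4ccccc4)c3)cc(OC(=O)c3ccc(O[Si](C)(C)C(C)(C)C)c(OCc4ccccc4)c3)c12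
F5 | step 1 | 4-(allyloxy)-3-hydroxybenzaldehyde | O=Cc1ccc(OCC=C)c(O)c1
F6 | step 1 | 4-(allyloxy)-3-(benzyloxy)benzaldehyde | O=Cc1ccc(OCC=C)c(OCc2ccccc2)c1
F7 | step 6 | 3-(benzyloxy)-2-{3-(benzyloxy)-4-[(2,2,2-trichloroethoxy)sulfonyloxy]phenyl}-5-hydroxy-4-oxo-4H-chromen-7-yl 2,2,2-trichloroethyl sulfate | O=c1c(OCc2ccccc2)c(-c2ccc(OS(=O)(=O)OCC(Cl)(Cl)Cl)c(OCc3ccccc3)c2)oc2cc(OS(=O)(=O)OCC(Cl)(Cl)Cl)cc(O)c12
F8 | step 6 | bis(ammonium) 3,5-dihydroxy-2-[3-hydroxy-4-(sulfonatooxy)phenyl]-4-oxo-4H-chromen-7-yl sulfate | O=c1c(O)c(-c2ccc(OS(=O)(=O)[O-])c(O)c2)oc2cc(OS(=O)(=O)[O-])cc(O)c12.[NH4+].[NH4+]
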